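The cyclohexene ring (carotenoid locants: C1 gem-dimethyl carbon, C2 methylene, C3 carbinol, C4=C5 alkene, C6 allylic methine) is disconnected into the two-carbon unit C3–C4 and the four-carbon unit C5–C6–C1–C2. In one nickel-catalysed operation ethoxyacetylene is inserted into the strained C5–C2 bond of a 2-substituted 3,3-dimethylcyclobutanone, forming C4–C5 and C2–C3 and giving a vinylogous ester. The step exploits quaternary C1 next to the C2 methylene: the cyclobutanone comes from isobutylene, and the alkylnickel intermediate has no β-hydrogen. C6 is set in a chiral keteniminium [2+2] cycloaddition. Methyllithium transposes the enone, C7 becomes a tetrazolyl sulfone, reagent-controlled reduction sets C3, and Julia–Kocienski olefination with crocetindial completes the polyene.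

Key step: step 3

Remarks
- Carotenoid locants are used throughout (ring C1–C6, exocyclic C7, polyene C8–C8'). The target is the (3S,6R) isomer, in which the C3 hydroxyl and the C6 polyene chain are cis.
- The auxiliary enantiomer that delivers the (S)-cyclobutanone 7 is the one used.
- Compounds 1, 2, 4, 8, 12 and 17 are taken as commercially available.

Step 1
Reactants: 1 3-[(tert-butyldimethylsilyl)oxy]propanoic acid; 2 trans-2,5-dimethylpyrrolidine (enantiomer chosen for the configuration of 7)
Product: 3 3-[(tert-butyldimethylsilyl)oxy]-1-(trans-2,5-dimethylpyrrolidin-1-yl)propan-1-one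
Conditions: DCC, HOBt (cat.), CH2Cl2, 0 °C → rt
Reagents that add atoms: none
Why: Carbodiimide-mediated amide coupling of an unhindered acid with a secondary amine, in which the silyl ether is inert and no stereocentre is touched.

Step 2
Reactants: 3 amide; 4 isobutylene
Product: 7 (2S)-2-{[(tert-butyldimethylsilyl)oxy]methyl}-3,3-dimethylcyclobutan-1-one, via keteniminium triflate 5 (not isolated), via cyclobutaniminium triflate 6 (not isolated)
Conditions: Tf2O, 2,4,6-collidine, 4 (excess, condensed), ClCH2CH2Cl, sealed vessel, −20 → 40 °C; then H2O, rt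
Reagents that add atoms: water O
Why: Keteniminium–alkene [2+2] cycloaddition, in which the CH2 terminus of isobutylene attacks the electrophilic central carbon (tertiary cation, then closure at the enamine carbon) and so fixes the 2-substituted 3,3-dimethyl pattern, while the C2-symmetric pyrrolidine shields one face of the enamine carbon and should set C6 before hydrolysis releases ketone and auxiliary.

Step 3
Reactants: 7 cyclobutanone; 8 ethoxyacetylene
Product: 9 (6S)-6-{[(tert-butyldimethylsilyl)oxy]methyl}-3-ethoxy-5,5-dimethylcyclohex-2-en-1-one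
Conditions: Ni(cod)2 (10 mol %), PCy3 (20 mol %), toluene, 60 °C, 8 added slowly by syringe pump
Reagents that add atoms: none
Why: Proposed new method: zerovalent nickel couples the cyclobutanone C=O and the ynol ether by oxidative cyclisation, the nucleophilic β-carbon of the ynol ether (C4) bonding to the carbonyl carbon C5 to give a spiro oxanickelacyclopentene; β-carbon elimination then cleaves the strained C5–C2 bond and reductive elimination joins C2 to the alkoxy-bearing C3. The closest known reaction type is the nickel-catalysed intermolecular insertion of internal dialkyl and aryl alkynes into the C(O)–C bond of 3,3-disubstituted cyclobutanones, which has not been shown for terminal ynol ethers. The six-membered ring is closed as a two-carbon ring expansion, by C(sp3)–C(sp2) reductive elimination from a seven-membered nickelacycle. No stereocentre is formed and C6 is not touched, so its configuration should be carried through. The step needs alkyne regioselectivity, secured by the polarisation of the ynol ether and by the preference of the unsubstituted alkyne carbon for the hindered carbonyl carbon, and site selectivity for the C5–C2 over the C5–C6 bond, secured by the less substituted methylene and by quaternary C1, which leaves the alkylnickel without β-hydrogen.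

Step 4
Reactants: 9 vinylogous ester
Product: 11 (4R)-4-(hydroxymethyl)-3,5,5-trimethylcyclohex-2-en-1-one, via tertiary carbinol 10 (not isolated)
Conditions: MeLi, CeCl3, THF, −78 °C; then 2 M HCl, THF, 0 °C → rt
Reagents that add atoms: methyllithium C[Li]; water O
Why: Stork–Danheiser alkylative carbonyl transposition, in which the weakly basic organocerium reagent adds 1,2 to the C5 carbonyl anti to the C6 substituent (a transient centre) and aqueous acid then ionises the tertiary allylic alcohol, hydrolyses the enol ether to the C3 ketone with the methyl-bearing C4=C5 alkene, and cleaves the primary silyl ether in the same pot without enolising C6.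

Step 5
Reactants: 11 hydroxy enone; 12 1-phenyl-1H-tetrazole-5-thiol
Product: 13 (4R)-3,5,5-trimethyl-4-{[(1-phenyl-1H-tetrazol-5-yl)sulfanyl]methyl}cyclohex-2-en-1-one
Conditions: PPh3, DIAD, THF, 0 °C → rt
Reagents that add atoms: none
Why: Mitsunobu thioetherification, an SN2 displacement of the primary oxyphosphonium by the acidic and weakly basic tetrazolethiolate, so that vinylogous β-elimination across C6–C7 should not compete and C6 is untouched.

Step 6
Reactants: 13 sulfide
Product: 14 (4R)-3,5,5-trimethyl-4-{[(1-phenyl-1H-tetrazol-5-yl)sulfonyl]methyl}cyclohex-2-en-1-one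
Conditions: (NH4)6Mo7O24·4H2O (cat.), 30% H2O2, EtOH, 0 °C → rt
Reagents that add atoms: hydrogen peroxide OO
Why: Molybdate-catalysed peroxide oxidation of sulfide to sulfone, which should be much faster than any reaction of the electron-poor enone alkene under these non-basic conditions.

Step 7
Reactants: 14 sulfone enone
Product: 16 (1S,4R)-3,5,5-trimethyl-4-{[(1-phenyl-1H-tetrazol-5-yl)sulfonyl]methyl}cyclohex-2-en-1-ol, via catechol borate 15 (not isolated)
Conditions: (R)-2-methyl-CBS-oxazaborolidine (20 mol %), catecholborane, toluene, −78 °C; then MeOH, aq. NaHCO3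
Reagents that add atoms: none
Why: Corey–Bakshi–Shibata reduction, in which the (R)-oxazaborolidine should bind the ketone with the C4=C5 alkenyl arm as the large group and deliver hydride to the Re face of C3, the face remote from the C6 substituent, giving the (S)-carbinol cis to C7 by reagent control under non-basic conditions that spare the sulfone and C6.

Step 8
Reactants: 16 hydroxy sulfone; 17 crocetindial
Product: 18 (3S,6R)-3-hydroxy-8'-apo-ε-caroten-8'-al
Conditions: KN(SiMe3)2 (2.1 equiv), THF, −78 °C; transferred into 17 (3 equiv) in THF, −60 °C → rt, dark; aq. NH4Cl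
Reagents that add atoms: none
Why: Julia–Kocienski olefination, in which the first equivalent of base gives a spectator C3 alkoxide and the second the sulfonyl carbanion, which adds to one formyl group of the dialdehyde held in excess, after which Smiles rearrangement and loss of SO2 and tetrazolate should give the (E)-C7=C8 alkene expected for a branched alkyl phenyltetrazolyl sulfone, the all-E product being purified by crystallisation.

Compound list
1 | 3-[(tert-butyldimethylsilyl)oxy]propanoic acid | OC(=O)CCO[Si](C)(C)C(C)(C)C | starting material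
2 | trans-2,5-dimethylpyrrolidine (one enantiomer; the SMILES of 2, 3, 5 and 6 omit the configuration of its stereocentres) | CC1CCC(C)N1 | starting material
3 | 3-[(tert-butyldimethylsilyl)oxy]-1-(trans-2,5-dimethylpyrrolidin-1-yl)propan-1-one | CC1CCC(C)N1C(=O)CCO[Si](C)(C)C(C)(C)C | intermediate
4 | isobutylene (2-methylpropene) | CC(C)=C | starting material
5 | keteniminium triflate: trans-1-{3-[(tert-butyldimethylsilyl)oxy]prop-1-en-1-ylidene}-2,5-dimethylpyrrolidinium triflate | CC1CCC(C)[N+]1=C=CCO[Si](C)(C)C(C)(C)C.[O-]S(=O)(=O)C(F)(F)F | intermediate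
6 | cyclobutaniminium triflate: trans-1-[(2R)-2-{[(tert-butyldimethylsilyl)oxy]methyl}-3,3-dimethylcyclobutylidene]-2,5-dimethylpyrrolidinium triflate | CC1CCC(C)[N+]1=C2CC(C)(C)[C@H]2CO[Si](C)(C)C(C)(C)C.[O-]S(=O)(=O)C(F)(F)F | intermediate
7 | (2S)-2-{[(tert-butyldimethylsilyl)oxy]methyl}-3,3-dimethylcyclobutan-1-one | O=C1CC(C)(C)[C@H]1CO[Si](C)(C)C(C)(C)C | intermediate
8 | ethoxyacetylene (ethyl ethynyl ether) | C#COCC | starting material
9 | (6S)-6-{[(tert-butyldimethylsilyl)oxy]methyl}-3-ethoxy-5,5-dimethylcyclohex-2-en-1-one | O=C1C=C(OCC)CC(C)(C)[C@H]1CO[Si](C)(C)C(C)(C)C | intermediate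
10 | tertiary carbinol (1R,6S)-6-{[(tert-butyldimethylsilyl)oxy]methyl}-3-ethoxy-1,5,5-trimethylcyclohex-2-en-1-ol (formed as its metal alkoxide; hydroxyl cis to the silyloxymethyl group) | C[C@]1(O)C=C(OCC)CC(C)(C)[C@H]1CO[Si](C)(C)C(C)(C)C | intermediate
11 | (4R)-4-(hydroxymethyl)-3,5,5-trimethylcyclohex-2-en-1-one | CC1=CC(=O)CC(C)(C)[C@H]1CO | intermediate
12 | 1-phenyl-1H-tetrazole-5-thiol | Sc1nnnn1-c1ccccc1 | starting material
13 | (4R)-3,5,5-trimethyl-4-{[(1-phenyl-1H-tetrazol-5-yl)sulfanyl]methyl}cyclohex-2-en-1-one | CC1=CC(=O)CC(C)(C)[C@H]1CSc1nnnn1-c1ccccc1 | intermediate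
14 | (4R)-3,5,5-trimethyl-4-{[(1-phenyl-1H-tetrazol-5-yl)sulfonyl]methyl}cyclohex-2-en-1-one | CC1=CC(=O)CC(C)(C)[C@H]1CS(=O)(=O)c1nnnn1-c1ccccc1 | intermediate
15 | catechol borate of 16: 2-{[(1S,4R)-3,5,5-trimethyl-4-{[(1-phenyl-1H-tetrazol-5-yl)sulfonyl]methyl}cyclohex-2-en-1-yl]oxy}-1,3,2-benzodioxaborole | CC1=C[C@@H](OB2Oc3ccccc3O2)CC(C)(C)[C@H]1CS(=O)(=O)c1nnnn1-c1ccccc1 | intermediate
16 | (1S,4R)-3,5,5-trimethyl-4-{[(1-phenyl-1H-tetrazol-5-yl)sulfonyl]methyl}cyclohex-2-en-1-ol (hydroxyl cis to the sulfonylmethyl group) | CC1=C[C@@H](O)CC(C)(C)[C@H]1CS(=O)(=O)c1nnnn1-c1ccccc1 | intermediate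
17 | crocetindial, (2E,4E,6E,8E,10E,12E,14E)-2,6,11,15-tetramethylhexadeca-2,4,6,8,10,12,14-heptaenedial | O=C/C(C)=C/C=C/C(C)=C/C=C/C=C(C)/C=C/C=C(\C)C=O | starting material
18 | (3S,6R)-3-hydroxy-8'-apo-ε-caroten-8'-al | CC1=C[C@@H](O)CC(C)(C)[C@H]1/C=C/C(C)=C/C=C/C(C)=C/C=C/C=C(C)/C=C/C=C(\C)C=O | target

Total step count: 8
Longest linear sequence: 8 steps (1 → 18)

Steps most likely to fail

Step 3 (Proposed new method). The terminal ynol ether may be consumed by nickel-catalysed oligomerisation before it cyclises with the ketone, the oxidative cyclisation may take the reverse regiochemistry, or β-carbon elimination may cleave toward C6. The fallback uses known chemistry, sets out from 7 and returns at 9, and makes the two bonds in separate operations (C2–C3 by aldol addition, C4–C5 by Dieckmann condensation). The kinetic lithium enolate of 7 (LiN(iPr)2, THF, −78 °C, deprotonation at the unsubstituted C2 methylene) is trapped with acetaldehyde to give aldol adduct F1. Dess–Martin oxidation gives 2-acetylcyclobutanone F2. NaOEt in EtOH adds to the strained ring carbonyl, retro-Claisen cleavage of C5–C2 gives a δ-keto ester, and Dieckmann condensation of its methyl ketone onto the ester closes cyclohexane-1,3-dione F3. EtOH with catalytic TsOH and azeotropic removal of water etherifies the less hindered C3 carbonyl and gives 9.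

Step 7. Facial selectivity may be poor if the neopentyl-type C2 arm competes with the alkenyl arm for the large-group site of the catalyst, or if a conformational bias of the ring opposes the catalyst. The fallback sets out from 14 and returns at 16. Luche reduction (NaBH4, CeCl3·7H2O, MeOH, −78 °C) should give 16 together with its C3 epimer, trans-alcohol F4. The two are separated by chromatography, and F4 is recycled by Mitsunobu inversion (4-nitrobenzoic acid, PPh3, DIAD, THF) to cis-4-nitrobenzoate F5, whose methanolysis (K2CO3, MeOH, 0 °C) gives 16.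

Step 2. Facial discrimination by the auxiliary in the stepwise cycloaddition may be insufficient, or the iminium salt may epimerise at C6 through its enamine before hydrolysis; either would erode the enantiomeric purity. The fallback sets out from 1 and returns at 7. Acid 1 is coupled with dimethylamine (DCC) to the achiral dimethylamide F6. The same keteniminium cycloaddition with 4 gives racemic cyclobutanone F7, which is resolved by preparative chromatography on a chiral stationary phase; the (S)-enantiomer is 7.

Further compounds
F1 | step 3 | (2S)-2-{[(tert-butyldimethylsilyl)oxy]methyl}-4-(1-hydroxyethyl)-3,3-dimethylcyclobutan-1-one (mixture at C4 and the carbinol carbon) | O=C1C(C(C)O)C(C)(C)[C@H]1CO[Si](C)(C)C(C)(C)C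
F2 | step 3 | (2S)-4-acetyl-2-{[(tert-butyldimethylsilyl)oxy]methyl}-3,3-dimethylcyclobutan-1-one | O=C1C(C(C)=O)C(C)(C)[C@H]1CO[Si](C)(C)C(C)(C)C
F3 | step 3 | (4S)-4-{[(tert-butyldimethylsilyl)oxy]methyl}-5,5-dimethylcyclohexane-1,3-dione | O=C1CC(=O)CC(C)(C)[C@H]1CO[Si](C)(C)C(C)(C)C
F4 | step 7 | (1R,4R)-3,5,5-trimethyl-4-{[(1-phenyl-1H-tetrazol-5-yl)sulfonyl]methyl}cyclohex-2-en-1-ol | CC1=C[C@H](O)CC(C)(C)[C@H]1CS(=O)(=O)c1nnnn1-c1ccccc1
F5 | step 7 | (1S,4R)-3,5,5-trimethyl-4-{[(1-phenyl-1H-tetrazol-5-yl)sulfonyl]methyl}cyclohex-2-en-1-yl 4-nitrobenzoate | CC1=C[C@@H](OC(=O)c2ccc(cc2)[N+](=O)[O-])CC(C)(C)[C@H]1CS(=O)(=O)c1nnnn1-c1ccccc1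
F6 | step 2 | 3-[(tert-butyldimethylsilyl)oxy]-N,N-dimethylpropanamide | CN(C)C(=O)CCO[Si](C)(C)C(C)(C)C
F7 | step 2 | racemic 2-{[(tert-butyldimethylsilyl)oxy]methyl}-3,3-dimethylcyclobutan-1-one | O=C1CC(C)(C)C1CO[Si](C)(C)C(C)(C)C
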